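The numbers in the tables come from a simulation with made-up constants; noise was put on by code.

We decide to reckon the larch flask in fractions of the charge, and to ask first what share of the electrophile the nucleophile can pay for.

in all of them: electrophile 0.47 M; free base 0.564 M

| flask | nucleophile | temperature | remark | time |
|---|---|---|---|---|
| larch | 0.47 M | 80 °C | the very flask that is asked about, followed so far |  |
| elm | 0.47 M | 65 °C | run made earlier |  |
| flask | 0.470 M | 80 °C |  | 8.0 d |

| run | time / d | product / % | electrophile / % |
|---|---|---|---|
| larch | 0.417 | 17 | 85 |
| larch | 1.25 | 30 | 70 |
| larch | 2.50 | 39 | 63 |
| larch | 4.00 | 44 | 56 |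
| larch | 5.00 | 49 | 53 |
| larch | 6.00 | 48 | 51 |
| elm | 0.833 | 8 | 90 |
| elm | 2.50 | 19 | 77 |
| elm | 5.00 | 27 | 69 |
| elm | 8.00 | 42 | 64 |
| elm | 10.0 | 42 | 59 |
| elm | 12.0 | 45 | 58 |

(readings scatter by 2 percentage points)

- product taken out counts as made
- the numbers in the tables scatter with a standard deviation of 2 percentage points
- additions bring no volume worth counting

- violet: at 8.0 d add free base, 100 % of the amount charged, then wait 8.0 d
- ochre: at 8.0 d raise the temperature by 10 K, then wait 8.0 d
- amber: at 8.0 d add nucleophile, 50.0 % of the amount charged, then wait 8.0 d
- teal: change nothing and wait 8.0 d more
- green: at 8.0 d take out 90 % of the product then present, then wait 8.0 d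

1. product, in percent of the electrophile first charged, at 8.0 d
2. the remedy with the largest gain of product, or "none" below 2 percentage points (violet / ochre / amber / teal / green / none)
3. product present, with what was taken out counted in, in percent of the electrophile first charged, after violet
4. product present, with what was taken out counted in, in percent of the electrophile first charged, after teal

Take the main step by itself, electrophile and nucleophile giving product one for one. With equal charges, product divided by electrophile left then grows in proportion to time, and the larch reading of 30 % at 1.25 d gives a rate of 0.343 d⁻¹. That promises 67.3 % at 6.00 d, far more than the 48 % read there.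

So we add one process: suppose each product costs a second nucleophile, which makes the nucleophile the limiting reagent despite the equal charges. Product then stops at 50.0 %, and we call this the ceiling: the nucleophile charge over twice the electrophile charge. Now the logarithm of electrophile left over nucleophile left grows in proportion to time, and the same reading gives 0.448 d⁻¹, so at 8.0 d the inverse ratio, nucleophile left over electrophile left, stands at 0.0278. Putting the ceiling in as first answer yields 49.3 %, and going round once more yields 49.3 %.

Then the rest. Larch holds more free base than electrophile and still reads less than the ceiling, so we let free base leave the ceiling where it is. The cooler elm run reads 45 % at 12.0 d, so we let temperature change when the ceiling is reached, not where it stands. Our reckoning therefore keeps violet, ochre, green and teal near 50.0 %, while amber lifts the ceiling to 75.0 % and is our choice.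

The forecast says 52 % now, violet as the best remedy, 74 % after violet and 57 % after teal, reasoning that “Rate proportional to free base, with about 2 base used per product (exhausted near 60%), fits both runs”. We part from it on what pays for the product: it names free base, we name nucleophile.

The flask gives 49.3 % now, 51.0 % after violet and 50.5 % after teal, and amber gains the most, 23 percentage points.

    electrophile + nucleophile ⇌ acid set free + product (K = 0.820, k = 0.0370 M⁻¹ h⁻¹, Ea = 83.0 kJ mol⁻¹, ΔH = −14.0 kJ mol⁻¹)
    nucleophile + acid set free ⇌ protonated nucleophile, settled at all times (K = 12000 M⁻¹, ΔH = 20.0 kJ mol⁻¹)
    acid set free + free base ⇌ salt of the base, settled at all times (K = 3.30 M⁻¹, ΔH = −37.0 kJ mol⁻¹)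
    (constants at 80 °C)

At 8.00 d the flask holds 48.3 % of its nucleophile charge as protonated nucleophile beside 49.3 % product, with 2.47 % of the nucleophile free and 99.5 % of the free base unbound. The ceiling under amber stands 26 points above the present product, against that gain. For the neighbour charged with 0.80 M of nucleophile the ceiling is 85.1 %, and at 8.00 d that neighbour holds 78.2 % product.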